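The plan cuts the lactone (O1, C2, C3, C4, C5) at O1–C2 and at the bond joining the C4 benzylic CH2 to catechol ring B. The feature exploited is that C4 bears two CH2 groups, C5 and the carbon leading to ring B, so it can enter as a carbon with two identical hydroxymethyl arms next to the already fixed C3, which holds the ring A benzyl group. In the key step acid closes the ring of an open-chain (R)-methyl ester diol with either arm and lets both lactones interconvert by acyl transfer until the 3,4-trans one dominates, delivering ring, O1–C2 bond and C4 configuration together. The diol comes from (R)-danshensu and a malonate.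

Key step: step 6

Remarks on the chemistry:
- The target is the (3R,4R)-trans lactone. The C4 descriptor is S in 10 and R in 11, 14 and 15 only because the CIP rank of the exocyclic CH2 group changes; the geometry is the same throughout.
- Diol ester 8 is taken into step 6 without chromatography, because any ring closure that starts during work-up enters the same equilibrium.
- The alcohol is converted into the bromide so that both partners in step 9 are bromides of comparable reactivity.

Step 1
Reactants: 1 sodium (R)-3-(3,4-dihydroxyphenyl)-2-hydroxypropanoate (danshensu sodium)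
Product: 2 methyl (R)-3-(3,4-dimethoxyphenyl)-2-hydroxypropanoate
Conditions: MeI (4 equiv), K2CO3 (3 equiv), DMF, 0 °C to rt, under N2
Reagents that add atoms: iodomethane, CI
Why: Williamson-type SN2 O-methylation of the carboxylate and both phenoxides should be clean because K2CO3 is too weak to deprotonate the secondary alcohol or the α-C–H, so the hydroxyl stays free and the (R) centre is untouched, while exclusion of air protects the catechol until it is capped.

Step 2
Reactants: 2 methyl (R)-3-(3,4-dimethoxyphenyl)-2-hydroxypropanoate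
Product: 3 methyl (R)-3-(3,4-dimethoxyphenyl)-2-{[(trifluoromethyl)sulfonyl]oxy}propanoate
Conditions: Tf2O (1.2 equiv), 2,6-lutidine (1.5 equiv), CH2Cl2, −78 to −30 °C; cold aqueous work-up, used at once
Reagents that add atoms: trifluoromethanesulfonic anhydride, O=S(=O)(OS(=O)(=O)C(F)(F)F)C(F)(F)F
Why: O-sulfonylation of the secondary alcohol with Tf2O and a hindered pyridine base occurs at oxygen only, so configuration is retained, and the low temperature keeps the reactive α-triflyloxy ester from eliminating before step 3.

Step 3
Reactants: 3 methyl (R)-3-(3,4-dimethoxyphenyl)-2-{[(trifluoromethyl)sulfonyl]oxy}propanoate; 4 dibenzyl malonate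
Product: 6 1,1-dibenzyl 2-methyl (2R)-3-(3,4-dimethoxyphenyl)propane-1,1,2-tricarboxylate, via sodium dibenzyl malonate 5 (not isolated)
Conditions: 4 (1.4 equiv), NaH (1.3 equiv), THF, 0 °C; then 3, 0 °C to rt
Reagents that add atoms: none
Why: SN2 displacement of an α-triflyloxy ester by the soft malonate anion 5 proceeds with Walden inversion and so sets the future C3 centre (the descriptor stays R only because the incoming carbon ranks below the ester group), and the very good leaving group allows substitution at 0 °C, where E2 toward the cinnamate is slow.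

Step 4
Reactants: 6 1,1-dibenzyl 2-methyl (2R)-3-(3,4-dimethoxyphenyl)propane-1,1,2-tricarboxylate
Product: 7 2-[(2R)-1-(3,4-dimethoxyphenyl)-3-methoxy-3-oxopropan-2-yl]propanedioic acid
Conditions: H2 (1 atm), 10% Pd/C, EtOAc, rt
Reagents that add atoms: none
Why: Hydrogenolysis of the two benzyl esters over Pd/C is selective because aryl methyl ethers and the methyl ester are inert to H2 here, and room temperature avoids decarboxylation of the malonic acid.

Step 5
Reactants: 7 2-[(2R)-1-(3,4-dimethoxyphenyl)-3-methoxy-3-oxopropan-2-yl]propanedioic acid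
Product: 8 methyl (2R)-2-(3,4-dimethoxybenzyl)-4-hydroxy-3-(hydroxymethyl)butanoate
Conditions: BH3·THF (4 equiv), THF, 0 °C to rt; then MeOH, co-evaporation
Reagents that add atoms: none
Why: Chemoselective borane reduction: carboxylic acids are reduced through acyloxyboranes much faster than esters, so both acid groups should go to CH2OH while the methyl ester and the C3 centre (no base present) are left alone.

Step 6
Reactants: 8 methyl (2R)-2-(3,4-dimethoxybenzyl)-4-hydroxy-3-(hydroxymethyl)butanoate
Product: 10 (3R,4S)-3-(3,4-dimethoxybenzyl)-4-(hydroxymethyl)dihydrofuran-2(3H)-one, via cis-hydroxymethyl lactone 9 (not isolated)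
Conditions: TsOH·H2O (10 mol %), PhMe (0.05 M), 60 °C, N2 sweep to remove MeOH
Reagents that add atoms: none
Why: Protonation of the ester carbonyl lets either hydroxymethyl oxygen add to C2 and expel methanol, so both the trans lactone 10 and the cis lactone 9 form at first. Each closure is a 5-exo-trig acyl substitution that makes the O1–C2 bond and the single new ring. The free CH2OH of either lactone can add to its own protonated carbonyl through a bridged tetrahedral intermediate and take over the acyl group, which swaps the arm that sits in the ring and thereby converts 9 into 10 and back (reopening by residual methanol is a second channel). The closest known reaction type is acid-catalysed γ-lactonisation of γ-hydroxy esters combined with the acyl migration known for β-(hydroxymethyl)-γ-butyrolactones. The new C4 centre is controlled by the existing C3 centre through the thermodynamic preference of 3,4-disubstituted γ-butyrolactones for the trans arrangement, which for (3R) means (4S). The step needs selectivity between the two diastereotopic arms on C4, and this is secured by reversibility plus the trans bias, while the absence of base keeps C3 from enolising, so an imperfect outcome would lower diastereomeric, not enantiomeric, purity.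

Step 7
Reactants: 10 (3R,4S)-3-(3,4-dimethoxybenzyl)-4-(hydroxymethyl)dihydrofuran-2(3H)-one
Product: 11 (3R,4R)-4-(bromomethyl)-3-(3,4-dimethoxybenzyl)dihydrofuran-2(3H)-one
Conditions: CBr4 (1.3 equiv), PPh3 (1.4 equiv), CH2Cl2, 0 °C to rt
Reagents that add atoms: tetrabromomethane, BrC(Br)(Br)Br
Why: Appel reaction: bromide displaces the alkoxyphosphonium ion by SN2 at the exocyclic CH2, which touches neither stereocentre, spares the lactone under neutral conditions and removes the hydroxyl needed for acyl migration, so C4 is locked.

Step 8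
Reactants: 12 4-bromocatechol
Product: 13 1,2-bis(benzyloxy)-4-bromobenzene
Conditions: BnBr (2.3 equiv), K2CO3 (3 equiv), DMF, 60 °C, under N2
Reagents that add atoms: benzyl bromide, BrCc1ccccc1
Why: Williamson ether synthesis: both phenoxides are benzylated by SN2 on BnBr, and the aryl bromide is inert to carbonate.

Step 9
Reactants: 11 (3R,4R)-4-(bromomethyl)-3-(3,4-dimethoxybenzyl)dihydrofuran-2(3H)-one; 13 1,2-bis(benzyloxy)-4-bromobenzene
Product: 14 (3R,4R)-4-[3,4-bis(benzyloxy)benzyl]-3-(3,4-dimethoxybenzyl)dihydrofuran-2(3H)-one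
Conditions: NiI2 (10 mol %), 4,4'-di-tert-butyl-2,2'-bipyridine (10 mol %), NaI (25 mol %), pyridine (10 mol %), Zn dust (2 equiv), DMPU, 60 °C
Reagents that add atoms: none
Why: Nickel-catalysed reductive cross-electrophile coupling of an aryl bromide with a primary alkyl bromide: zerovalent nickel inserts into the aryl C–Br bond, the alkyl bromide is reduced to a radical that the arylnickel species captures, and reductive elimination forms the CH2–aryl bond with zinc as terminal reductant, while neither stereocentre is at the reacting carbon and lactone and ethers are tolerated.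

Step 10
Reactants: 14 (3R,4R)-4-[3,4-bis(benzyloxy)benzyl]-3-(3,4-dimethoxybenzyl)dihydrofuran-2(3H)-one
Product: 15 (3R,4R)-4-(3,4-dihydroxybenzyl)-3-(3,4-dimethoxybenzyl)dihydrofuran-2(3H)-one
Conditions: H2 (1 atm), 10% Pd/C, EtOAc/THF, rt; work-up under N2
Reagents that add atoms: none
Why: Hydrogenolysis of the two aryl benzyl ethers over Pd/C frees the catechol, while methyl ethers, lactone, benzylic C–C bonds and both stereocentres are unaffected.

Compound list
1 | sodium (R)-3-(3,4-dihydroxyphenyl)-2-hydroxypropanoate (danshensu sodium) | [Na+].[O-]C(=O)[C@H](O)Cc1ccc(O)c(O)c1 | starting material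
2 | methyl (R)-3-(3,4-dimethoxyphenyl)-2-hydroxypropanoate | COC(=O)[C@H](O)Cc1ccc(OC)c(OC)c1 | intermediate
3 | methyl (R)-3-(3,4-dimethoxyphenyl)-2-{[(trifluoromethyl)sulfonyl]oxy}propanoate | COC(=O)[C@H](OS(=O)(=O)C(F)(F)F)Cc1ccc(OC)c(OC)c1 | intermediate
4 | dibenzyl malonate | O=C(CC(=O)OCc1ccccc1)OCc1ccccc1 | starting material
5 | sodium dibenzyl malonate (enolate of 4, formed in the flask in step 3) | [Na+].O=C([CH-]C(=O)OCc1ccccc1)OCc1ccccc1 | intermediate
6 | 1,1-dibenzyl 2-methyl (2R)-3-(3,4-dimethoxyphenyl)propane-1,1,2-tricarboxylate | COc1ccc(C[C@@H](C(=O)OC)C(C(=O)OCc2ccccc2)C(=O)OCc2ccccc2)cc1OC | intermediate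
7 | 2-[(2R)-1-(3,4-dimethoxyphenyl)-3-methoxy-3-oxopropan-2-yl]propanedioic acid | COc1ccc(C[C@@H](C(=O)OC)C(C(=O)O)C(=O)O)cc1OC | intermediate
8 | methyl (2R)-2-(3,4-dimethoxybenzyl)-4-hydroxy-3-(hydroxymethyl)butanoate | COc1ccc(C[C@@H](C(=O)OC)C(CO)CO)cc1OC | intermediate
9 | (3R,4R)-3-(3,4-dimethoxybenzyl)-4-(hydroxymethyl)dihydrofuran-2(3H)-one (cis lactone, formed in the flask in step 6) | COc1ccc(C[C@H]2C(=O)OC[C@H]2CO)cc1OC | intermediate
10 | (3R,4S)-3-(3,4-dimethoxybenzyl)-4-(hydroxymethyl)dihydrofuran-2(3H)-one (trans lactone) | COc1ccc(C[C@H]2C(=O)OC[C@@H]2CO)cc1OC | intermediate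
11 | (3R,4R)-4-(bromomethyl)-3-(3,4-dimethoxybenzyl)dihydrofuran-2(3H)-one | COc1ccc(C[C@H]2C(=O)OC[C@@H]2CBr)cc1OC | intermediate
12 | 4-bromocatechol (4-bromobenzene-1,2-diol) | Oc1ccc(Br)cc1O | starting material
13 | 1,2-bis(benzyloxy)-4-bromobenzene | Brc1ccc(OCc2ccccc2)c(OCc2ccccc2)c1 | intermediate
14 | (3R,4R)-4-[3,4-bis(benzyloxy)benzyl]-3-(3,4-dimethoxybenzyl)dihydrofuran-2(3H)-one | COc1ccc(C[C@H]2C(=O)OC[C@@H]2Cc2ccc(OCc3ccccc3)c(OCc3ccccc3)c2)cc1OC | intermediate
15 | (3R,4R)-4-(3,4-dihydroxybenzyl)-3-(3,4-dimethoxybenzyl)dihydrofuran-2(3H)-one | COc1ccc(C[C@H]2C(=O)OC[C@@H]2Cc2ccc(O)c(O)c2)cc1OC | target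

Total steps: 10. Longest linear sequence: 9 steps (steps 1 to 7, 9 and 10, from 1); step 8 is a one-step side branch.

Steps most likely to fail

Step 6. The acyl transfer between the two arms may be too slow to reach equilibrium, the equilibrium may leave a sizeable share of the cis lactone, or more forcing acid may begin to enolise C3. The fallback gives up arm selection and sets the trans relationship kinetically by enolate alkylation. It sets out from 13. Magnesium insertion (Mg, THF) gives [3,4-bis(benzyloxy)phenyl]magnesium bromide F1. With catalytic CuI at −30 °C this opens commercial ethyl (1S,5R)-2-oxo-3-oxabicyclo[3.1.0]hexane-1-carboxylate (CCOC(=O)[C@]12C[C@H]1COC2=O) at the cyclopropane CH2 by homoconjugate addition, giving ethyl (4R)-4-[3,4-bis(benzyloxy)benzyl]-2-oxotetrahydrofuran-3-carboxylate F2. Krapcho dealkoxycarbonylation (LiCl, wet DMSO, 140 °C) gives (R)-4-[3,4-bis(benzyloxy)benzyl]dihydrofuran-2(3H)-one F3. Its lithium enolate (LiN(SiMe3)2, THF, −78 °C) is alkylated by 3,4-dimethoxybenzyl bromide on the face opposite the C4 substituent, the standard entry to trans-dibenzylbutyrolactones, and the route is rejoined at 14. Steps 1 to 7 and 9 are then not needed.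

Step 9. The alkyl bromide may be consumed by homocoupling or hydrodehalogenation before the electron-rich aryl bromide has undergone oxidative addition, or the intermediate primary radical may be lost to side reactions. The fallback replaces the radical cross-electrophile manifold by a preformed organozinc nucleophile and palladium catalysis. It sets out from 11. Zinc insertion (Zn dust, I2 5 mol %, DMA, 70 °C) gives {[(3R,4R)-4-(3,4-dimethoxybenzyl)-5-oxotetrahydrofuran-3-yl]methyl}zinc bromide F4. Negishi coupling of this with 13 (Pd(OAc)2 2 mol %, SPhos 4 mol %, THF/DMA, 50 °C) returns to the route at 14.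

Step 3. Elimination of triflic acid toward the conjugated cinnamate, helped by the benzylic β-hydrogens, or erosion of configuration at the α-carbon through aryl participation, may compete with substitution. The fallback replaces substitution at a saturated α-carbon by enantioselective allylic alkylation. It sets out from 4. Methyleugenol (4-allyl-1,2-dimethoxybenzene) and excess allyl methyl carbonate undergo cross-metathesis (second-generation Hoveyda–Grubbs catalyst, CH2Cl2, 40 °C) to (E)-4-(3,4-dimethoxyphenyl)but-2-en-1-yl methyl carbonate F5. The enolate 5 made from 4 then attacks the substituted allyl terminus under [Ir(cod)Cl]2 and a chiral BINOL-derived phosphoramidite ligand (THF, rt, ligand enantiomer chosen for the S product), giving dibenzyl 2-[(2S)-1-(3,4-dimethoxyphenyl)but-3-en-2-yl]propanedioate F6. Lemieux–Johnson cleavage of the vinyl group (K2OsO4·2H2O cat., NaIO4, 2,6-lutidine, dioxane/H2O) gives dibenzyl 2-[(2R)-1-(3,4-dimethoxyphenyl)-3-oxopropan-2-yl]propanedioate F7, which is oxidised at once (Pinnick oxidation: NaClO2, NaH2PO4, 2-methyl-2-butene, t-BuOH/H2O) to (2R)-4-(benzyloxy)-3-[(benzyloxy)carbonyl]-2-(3,4-dimethoxybenzyl)-4-oxobutanoic acid F8. Esterification with Me3SiCHN2 (MeOH/PhMe, 0 °C) returns to the route at 6.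

Further compounds
F1 | step 6 | [3,4-bis(benzyloxy)phenyl]magnesium bromide | Br[Mg]c1ccc(OCc2ccccc2)c(OCc2ccccc2)c1
F2 | step 6 | ethyl (4R)-4-[3,4-bis(benzyloxy)benzyl]-2-oxotetrahydrofuran-3-carboxylate (C3 epimers) | CCOC(=O)C1C(=O)OC[C@@H]1Cc1ccc(OCc2ccccc2)c(OCc2ccccc2)c1
F3 | step 6 | (R)-4-[3,4-bis(benzyloxy)benzyl]dihydrofuran-2(3H)-one | O=C1C[C@@H](Cc2ccc(OCc3ccccc3)c(OCc3ccccc3)c2)CO1
F4 | step 9 | {[(3R,4R)-4-(3,4-dimethoxybenzyl)-5-oxotetrahydrofuran-3-yl]methyl}zinc bromide | COc1ccc(C[C@H]2C(=O)OC[C@@H]2C[Zn]Br)cc1OC
F5 | step 3 | (E)-4-(3,4-dimethoxyphenyl)but-2-en-1-yl methyl carbonate | COC(=O)OC/C=C/Cc1ccc(OC)c(OC)c1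
F6 | step 3 | dibenzyl 2-[(2S)-1-(3,4-dimethoxyphenyl)but-3-en-2-yl]propanedioate | COc1ccc(C[C@@H](C=C)C(C(=O)OCc2ccccc2)C(=O)OCc2ccccc2)cc1OC
F7 | step 3 | dibenzyl 2-[(2R)-1-(3,4-dimethoxyphenyl)-3-oxopropan-2-yl]propanedioate | COc1ccc(C[C@@H](C=O)C(C(=O)OCc2ccccc2)C(=O)OCc2ccccc2)cc1OC
F8 | step 3 | (2R)-4-(benzyloxy)-3-[(benzyloxy)carbonyl]-2-(3,4-dimethoxybenzyl)-4-oxobutanoic acid | COc1ccc(C[C@@H](C(=O)O)C(C(=O)OCc2ccccc2)C(=O)OCc2ccccc2)cc1OC
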